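The α-methylene-γ-lactone is cut across O–C6 and C7–C11 (germacrane numbering). Because C6 is allylic to the C4=C5 olefin of the ten-membered ring, the lactone ring (O, C6, C7, C11, C12) can be laid onto a C4=C5–C6=C7 diene. In the key step 2-bromoacrylic acid is annulated under palladium catalysis onto a preformed (1(10)Z,4Z,6E)-cyclodecatriene, which forms both bonds, the lactone ring and the C6 and C7 stereocentres in one operation. The triene comes from a chelation-controlled union of a Z,Z-bromo-iodo-diene with a chiral-pool α-alkoxy aldehyde (C8, C9) and an intramolecular Suzuki coupling that fixes the E,Z-diene.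

Key step: step 14

Remark on the chemistry: locants follow germacrane numbering (ring C1–C10, lactone carbons C11–C13, C14 = CH2O carbon on C10, C15 = methyl on C4), α/β refer to the usual germacranolide drawing (C11 on C7 is β), and the six starting materials are assumed to be commercially available.

Step 1
Reactants: 1 but-3-yn-1-ol
Product: 4 (Z)-4-bromo-3-methylbut-3-en-1-ol, via E-alkenylalane 2 (not isolated), via chelated Z-alkenylalane 3 (not isolated)
Conditions: Me3Al (3 equiv), Cp2ZrCl2 (0.25 equiv), ClCH2CH2Cl, 23 °C; then AlCl3, 50 °C; then NBS, THF, −30 °C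
Reagents that add atoms: trimethylaluminium C[Al](C)C; N-bromosuccinimide O=C1CCC(=O)N1Br
Why: Zirconium-catalysed Negishi carboalumination adds methyl and aluminium syn, the aluminium alkoxide then drives chelation-controlled isomerization to the Z-alkenylalane (anti-carbometalation of a homopropargylic alcohol), and bromodealumination should proceed with retention.

Step 2
Reactants: 4 (Z)-4-bromo-3-methylbut-3-en-1-ol; 5 2-(prop-2-yn-1-yloxy)tetrahydro-2H-pyran
Product: 9 (Z)-7-bromo-6-methylhept-6-en-2-yn-1-ol, via lithium acetylide 6 (not isolated), via triflate 7 (not isolated), via THP ether 8 (not isolated)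
Conditions: 4, Tf2O, 2,6-lutidine, CH2Cl2, −78 °C; 5, n-BuLi, THF/DMPU, −78 °C, then crude triflate, −78 → −20 °C; then p-TsOH·H2O, MeOH, 23 °C
Reagents that add atoms: none
Why: SN2 alkylation of a lithium acetylide by a primary triflate at low temperature, where substitution should outrun elimination, is followed by acid-catalysed acetal exchange that frees the propargylic alcohol; no stereocentre is formed and the Z-bromoalkene is untouched.

Step 3
Reactants: 9 (Z)-7-bromo-6-methylhept-6-en-2-yn-1-ol
Product: 10 (2Z,6Z)-7-bromo-6-methyl-2-(tributylstannyl)hepta-2,6-dien-1-ol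
Conditions: n-Bu3SnH, [Cp*RuCl]4 (3 mol %), CH2Cl2, 23 °C
Reagents that add atoms: tributyltin hydride CCCC[SnH](CCCC)CCCC
Why: Ruthenium-catalysed trans-hydrostannation of a propargylic alcohol, in which the hydroxyl group steers tin to the proximal alkyne carbon and hydrogen adds anti, should set the 2Z geometry with tin cis to the carbon chain.

Step 4
Reactants: 10 (2Z,6Z)-7-bromo-6-methyl-2-(tributylstannyl)hepta-2,6-dien-1-ol
Product: 11 (2Z,6Z)-7-bromo-2-iodo-6-methylhepta-2,6-dien-1-ol
Conditions: I2, CH2Cl2, 0 °C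
Reagents that add atoms: iodine II
Why: Iododestannylation of an alkenylstannane occurs with retention of olefin geometry and is much faster than any reaction of the bromoalkene.

Step 5
Reactants: 11 (2Z,6Z)-7-bromo-2-iodo-6-methylhepta-2,6-dien-1-ol
Product: 12 tert-butyl{[(2Z,6Z)-7-bromo-2-iodo-6-methylhepta-2,6-dien-1-yl]oxy}dimethylsilane
Conditions: TBSCl, imidazole, DMF, 23 °C
Reagents that add atoms: tert-butyldimethylsilyl chloride CC(C)(C)[Si](C)(C)Cl
Why: Standard silyl ether formation masks the primary allylic hydroxyl (the later C14–OH) for the organometallic step.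

Step 6
Reactants: 13 (S)-but-3-ene-1,2-diol
Product: 14 (4S)-2-(4-methoxyphenyl)-4-vinyl-1,3-dioxolane
Conditions: 4-MeOC6H4CH(OMe)2, camphorsulfonic acid (cat.), CH2Cl2, 23 °C
Reagents that add atoms: 4-methoxybenzaldehyde dimethyl acetal COc1ccc(C(OC)OC)cc1
Why: Acid-catalysed transacetalization of the 1,2-diol gives the 4-methoxybenzylidene acetal without touching the stereocentre that becomes C8.

Step 7
Reactants: 14 (4S)-2-(4-methoxyphenyl)-4-vinyl-1,3-dioxolane
Product: 15 (S)-2-[(4-methoxybenzyl)oxy]but-3-en-1-ol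
Conditions: i-Bu2AlH, CH2Cl2, −78 → 0 °C
Reagents that add atoms: none
Why: Regioselective reductive acetal opening, in which i-Bu2AlH coordinates the less hindered primary oxygen and delivers hydride to the acetal carbon, should leave the 4-methoxybenzyl ether on the secondary oxygen.

Step 8
Reactants: 15 (S)-2-[(4-methoxybenzyl)oxy]but-3-en-1-ol
Product: 16 (S)-2-[(4-methoxybenzyl)oxy]but-3-enal
Conditions: Dess–Martin periodinane, NaHCO3, CH2Cl2, 0 °C; used at once
Reagents that add atoms: none
Why: Dess–Martin oxidation under buffered non-basic conditions should give the α-alkoxy β,γ-unsaturated aldehyde without epimerization or double-bond migration.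

Step 9
Reactants: 12 tert-butyl{[(2Z,6Z)-7-bromo-2-iodo-6-methylhepta-2,6-dien-1-yl]oxy}dimethylsilane; 16 (S)-2-[(4-methoxybenzyl)oxy]but-3-enal
Product: 19 (3S,4S,5Z,9Z)-10-bromo-5-{[(tert-butyldimethylsilyl)oxy]methyl}-3-[(4-methoxybenzyl)oxy]-9-methyldeca-1,5,9-trien-4-ol, via alkenyllithium 17 (not isolated), via alkenylmagnesium bromide 18 (not isolated)
Conditions: 12, t-BuLi (2.0 equiv), Et2O, −100 °C; MgBr2·OEt2, −78 °C; then 16, CH2Cl2, −78 °C
Reagents that add atoms: none
Why: Iodine–lithium exchange is far faster than bromine–lithium exchange at −100 °C, and after transmetalation to magnesium the alkenyl nucleophile adds to the Cram chelate of the α-alkoxy aldehyde from the face of the small hydrogen, which should set C9 (S) syn to C8 (chelation-controlled 1,2-addition).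

Step 10
Reactants: 20 2-hydroxy-2-methylpropanoic acid
Product: 22 2-methyl-2-[(triethylsilyl)oxy]propanoyl chloride, via bis-silyl ester 21 (not isolated)
Conditions: Et3SiCl (2.2 equiv), imidazole, DMF, 23 °C; then (COCl)2, DMF (cat.), CH2Cl2, 0 → 23 °C
Reagents that add atoms: chlorotriethylsilane CC[Si](Cl)(CC)CC; oxalyl chloride O=C(Cl)C(Cl)=O
Why: Silylation of both hydroxyl functions followed by the oxalyl chloride/DMF conversion of the silyl ester into the acid chloride should give the O-protected acylating agent.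

Step 11
Reactants: 19 (3S,4S,5Z,9Z)-10-bromo-5-{[(tert-butyldimethylsilyl)oxy]methyl}-3-[(4-methoxybenzyl)oxy]-9-methyldeca-1,5,9-trien-4-ol; 22 2-methyl-2-[(triethylsilyl)oxy]propanoyl chloride
Product: 23 (3S,4S,5Z,9Z)-10-bromo-5-{[(tert-butyldimethylsilyl)oxy]methyl}-3-[(4-methoxybenzyl)oxy]-9-methyldeca-1,5,9-trien-4-yl 2-methyl-2-[(triethylsilyl)oxy]propanoate
Conditions: DMAP, Et3N, CH2Cl2, 0 → 40 °C
Reagents that add atoms: none
Why: DMAP-catalysed acylation of the secondary allylic alcohol by the acid chloride (nucleophilic catalysis) proceeds with retention at C9.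

Step 12
Reactants: 23 the C9 ester of step 11; 24 4,4,5,5-tetramethyl-2-vinyl-1,3,2-dioxaborolane
Product: 25 (1E,3S,4S,5Z,9Z)-10-bromo-5-{[(tert-butyldimethylsilyl)oxy]methyl}-3-[(4-methoxybenzyl)oxy]-9-methyl-1-(4,4,5,5-tetramethyl-1,3,2-dioxaborolan-2-yl)deca-1,5,9-trien-4-yl 2-methyl-2-[(triethylsilyl)oxy]propanoate
Conditions: second-generation Grubbs catalyst (10 mol %), 24 (3 equiv), CH2Cl2, 40 °C
Reagents that add atoms: none
Why: Olefin cross-metathesis of the terminal vinyl group with the vinylboronate is E-selective and should leave the trisubstituted olefins and the bromoalkene untouched.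

Step 13
Reactants: 25 the E-alkenylboronate of step 12
Product: 26 (1(10)Z,4Z,6E)-14-(tert-butyldimethylsilyloxy)-8β-(4-methoxybenzyloxy)-9α-[2-methyl-2-(triethylsilyloxy)propanoyloxy]-11,12,13-trinorgermacra-1(10),4,6-triene
Conditions: Pd(PPh3)4 (20 mol %), TlOEt (3 equiv), THF/H2O 3:1, 23 °C, 1 mM, slow addition
Reagents that add atoms: none
Why: Intramolecular Suzuki–Miyaura coupling of the Z-bromoalkene with the E-alkenylboronate under high dilution should close the ten-membered ring with retention at both olefins, which fixes the (4Z,6E)-diene, and the thallium base allows coupling at room temperature without ester cleavage.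

Step 14
Reactants: 26 the macrocyclic triene of step 13; 27 2-bromoacrylic acid
Product: 29 14-(tert-butyldimethylsilyloxy)-8β-(4-methoxybenzyloxy)-9α-[2-methyl-2-(triethylsilyloxy)propanoyloxy]germacra-1(10)Z,4Z,11(13)-trien-12,6α-olide, via allylpalladium bromide 28 (not isolated)
Conditions: 27 (3 equiv, in portions), Pd(OAc)2 (10 mol %), n-Bu4NCl, K2CO3, DMF, 70 °C
Reagents that add atoms: none
Why: Zerovalent palladium inserts into the C–Br bond of 27, the alkenylpalladium adds syn across the strained E-C6=C7 olefin with C11 going to C7 (the monosubstituted diene terminus, whereas C4 carries the methyl group), and the allylpalladium 28 (C6–C5–C4) is captured at C6 by the tethered carboxylate. The closest known reaction is the Larock-type palladium-catalysed heteroannulation of cyclic 1,3-dienes by vinylic or aryl halides that carry a carboxylic acid, which gives net syn addition. The γ-lactone closes by 5-exo attack of the carboxylate oxygen on the allyl terminus C6 (C–O bond formation on the palladium-bearing face) in preference to seven-membered closure at C4, and the ring holds C4=C5 in the Z geometry. C7 is controlled by the C8 stereocentre: the ring chain (C9) blocks one face of the E-olefin, the C8–O bond lies in the olefin plane (inside-alkoxy arrangement) and H8 points to the open face, so C11 should enter cis to O8 (7β). C6 is controlled by C7, because carbon and oxygen are both delivered from the peripheral face and syn addition across an E-olefin gives the trans-fused lactone (6α-O, H6 and H7 anti). The step needs site selectivity for the diene over the 1(10)-olefin and over ionization of the allylic C9 ester, which the conjugation and strain of the diene and the phosphine-free conditions (fast oxidative addition to 27) should secure.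

Step 15
Reactants: 29 the lactone of step 14
Product: 30 14-(tert-butyldimethylsilyloxy)-8β-hydroxy-9α-[2-methyl-2-(triethylsilyloxy)propanoyloxy]germacra-1(10)Z,4Z,11(13)-trien-12,6α-olide
Conditions: DDQ, CH2Cl2/pH 7 buffer, 0 → 23 °C
Reagents that add atoms: none
Why: Oxidative cleavage of the 4-methoxybenzyl ether by DDQ (single-electron oxidation, then hydrolysis of the oxocarbenium ion) should free the C8 hydroxyl without affecting silyl ethers, esters or the lactone.

Step 16
Reactants: 30 the 8β-alcohol of step 15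
Product: 31 14-(tert-butyldimethylsilyloxy)-8β-(2-methylpropanoyloxy)-9α-[2-methyl-2-(triethylsilyloxy)propanoyloxy]germacra-1(10)Z,4Z,11(13)-trien-12,6α-olide
Conditions: i-PrCOCl, pyridine, DMAP (cat.), CH2Cl2, 0 → 23 °C
Reagents that add atoms: isobutyryl chloride CC(C)C(Cl)=O
Why: DMAP-catalysed acylation of the C8 alcohol under mild conditions is chosen to avoid acyl migration from O9 and conjugate addition to the methylene lactone.

Step 17
Reactants: 31 the bis-silyl diester of step 16
Product: 32 (6R,7S,8S,9S)-14-hydroxy-9α-(2-hydroxy-2-methylpropanoyloxy)-8β-(2-methylpropanoyloxy)germacra-1(10)Z,4Z,11(13)-trien-12,6α-olide (CNP0220567.2)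
Conditions: HF·pyridine, pyridine, THF, 0 → 23 °C
Reagents that add atoms: none
Why: Buffered fluoride-mediated desilylation should remove the primary tert-butyldimethylsilyl and the tertiary triethylsilyl ethers while the esters and the α-methylene lactone stay intact.

Compound list
1 | but-3-yn-1-ol | C#CCCO | starting material
2 | E-alkenylalane from syn-carboalumination | C[Al](C)OCC/C(C)=C/[Al](C)C | intermediate
3 | chelated Z-alkenylalane (2,4-dimethyl-1-oxa-2-aluminacyclohex-3-ene) | C[Al]1OCCC(C)=C1 | intermediate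
4 | (Z)-4-bromo-3-methylbut-3-en-1-ol | OCC/C(C)=C\Br | intermediate
5 | 2-(prop-2-yn-1-yloxy)tetrahydro-2H-pyran | C#CCOC1CCCCO1 | starting material
6 | lithium acetylide of 5 | [Li]C#CCOC1CCCCO1 | intermediate
7 | (Z)-4-bromo-3-methylbut-3-en-1-yl trifluoromethanesulfonate | O=S(=O)(OCC/C(C)=C\Br)C(F)(F)F | intermediate
8 | 2-{[(Z)-7-bromo-6-methylhept-6-en-2-yn-1-yl]oxy}tetrahydro-2H-pyran | Br/C=C(/C)CCC#CCOC1CCCCO1 | intermediate
9 | (Z)-7-bromo-6-methylhept-6-en-2-yn-1-ol | Br/C=C(/C)CCC#CCO | intermediate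
10 | (2Z,6Z)-7-bromo-6-methyl-2-(tributylstannyl)hepta-2,6-dien-1-ol | Br/C=C(/C)CC/C=C(/CO)[Sn](CCCC)(CCCC)CCCC | intermediate
11 | (2Z,6Z)-7-bromo-2-iodo-6-methylhepta-2,6-dien-1-ol | Br/C=C(/C)CC/C=C(/CO)I | intermediate
12 | tert-butyl{[(2Z,6Z)-7-bromo-2-iodo-6-methylhepta-2,6-dien-1-yl]oxy}dimethylsilane | Br/C=C(/C)CC/C=C(/CO[Si](C)(C)C(C)(C)C)I | intermediate
13 | (S)-but-3-ene-1,2-diol | C=C[C@H](O)CO | starting material
14 | (4S)-2-(4-methoxyphenyl)-4-vinyl-1,3-dioxolane (acetal epimers) | C=C[C@H]1COC(c2ccc(OC)cc2)O1 | intermediate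
15 | (S)-2-[(4-methoxybenzyl)oxy]but-3-en-1-ol | C=C[C@H](OCc1ccc(OC)cc1)CO | intermediate
16 | (S)-2-[(4-methoxybenzyl)oxy]but-3-enal | C=C[C@H](OCc1ccc(OC)cc1)C=O | intermediate
17 | alkenyllithium from 12 | [Li]/C(CO[Si](C)(C)C(C)(C)C)=C\CC/C(C)=C\Br | intermediate
18 | alkenylmagnesium bromide from 12 | Br[Mg]/C(CO[Si](C)(C)C(C)(C)C)=C\CC/C(C)=C\Br | intermediate
19 | (3S,4S,5Z,9Z)-10-bromo-5-{[(tert-butyldimethylsilyl)oxy]methyl}-3-[(4-methoxybenzyl)oxy]-9-methyldeca-1,5,9-trien-4-ol | C=C[C@H](OCc1ccc(OC)cc1)[C@@H](O)/C(CO[Si](C)(C)C(C)(C)C)=C\CC/C(C)=C\Br | intermediate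
20 | 2-hydroxy-2-methylpropanoic acid | CC(C)(O)C(=O)O | starting material
21 | triethylsilyl 2-methyl-2-[(triethylsilyl)oxy]propanoate | CC[Si](CC)(CC)OC(C)(C)C(=O)O[Si](CC)(CC)CC | intermediate
22 | 2-methyl-2-[(triethylsilyl)oxy]propanoyl chloride | CC[Si](CC)(CC)OC(C)(C)C(Cl)=O | intermediate
23 | (3S,4S,5Z,9Z)-10-bromo-5-{[(tert-butyldimethylsilyl)oxy]methyl}-3-[(4-methoxybenzyl)oxy]-9-methyldeca-1,5,9-trien-4-yl 2-methyl-2-[(triethylsilyl)oxy]propanoate | C=C[C@H](OCc1ccc(OC)cc1)[C@@H](OC(=O)C(C)(C)O[Si](CC)(CC)CC)/C(CO[Si](C)(C)C(C)(C)C)=C\CC/C(C)=C\Br | intermediate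
24 | 4,4,5,5-tetramethyl-2-vinyl-1,3,2-dioxaborolane | C=CB1OC(C)(C)C(C)(C)O1 | starting material
25 | E-alkenyl pinacol boronate of 23 (1E,3S,4S,5Z,9Z) | CC1(C)OB(/C=C/[C@H](OCc2ccc(OC)cc2)[C@@H](OC(=O)C(C)(C)O[Si](CC)(CC)CC)/C(CO[Si](C)(C)C(C)(C)C)=C\CC/C(C)=C\Br)OC1(C)C | intermediate
26 | (1(10)Z,4Z,6E)-14-(tert-butyldimethylsilyloxy)-8β-(4-methoxybenzyloxy)-9α-[2-methyl-2-(triethylsilyloxy)propanoyloxy]-11,12,13-trinorgermacra-1(10),4,6-triene | [C@H]1(OCc2ccc(OC)cc2)/C=C/C=C(/C)CC/C=C(/CO[Si](C)(C)C(C)(C)C)[C@@H]1OC(=O)C(C)(C)O[Si](CC)(CC)CC | intermediate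
27 | 2-bromoacrylic acid | C=C(Br)C(=O)O | starting material
28 | allylpalladium bromide after carbopalladation, drawn in its C6-bound form (C11 and Pd on the same face) | C=C(C(=O)O)[C@H]1[C@H]([Pd]Br)/C=C(/C)CC/C=C(/CO[Si](C)(C)C(C)(C)C)[C@H](OC(=O)C(C)(C)O[Si](CC)(CC)CC)[C@H]1OCc1ccc(OC)cc1 | intermediate
29 | 14-(tert-butyldimethylsilyloxy)-8β-(4-methoxybenzyloxy)-9α-[2-methyl-2-(triethylsilyloxy)propanoyloxy]germacra-1(10)Z,4Z,11(13)-trien-12,6α-olide | C=C1C(=O)O[C@@H]2/C=C(/C)CC/C=C(/CO[Si](C)(C)C(C)(C)C)[C@H](OC(=O)C(C)(C)O[Si](CC)(CC)CC)[C@@H](OCc3ccc(OC)cc3)[C@@H]12 | intermediate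
30 | 14-(tert-butyldimethylsilyloxy)-8β-hydroxy-9α-[2-methyl-2-(triethylsilyloxy)propanoyloxy]germacra-1(10)Z,4Z,11(13)-trien-12,6α-olide | C=C1C(=O)O[C@@H]2/C=C(/C)CC/C=C(/CO[Si](C)(C)C(C)(C)C)[C@H](OC(=O)C(C)(C)O[Si](CC)(CC)CC)[C@@H](O)[C@@H]12 | intermediate
31 | 14-(tert-butyldimethylsilyloxy)-8β-(2-methylpropanoyloxy)-9α-[2-methyl-2-(triethylsilyloxy)propanoyloxy]germacra-1(10)Z,4Z,11(13)-trien-12,6α-olide | C=C1C(=O)O[C@@H]2/C=C(/C)CC/C=C(/CO[Si](C)(C)C(C)(C)C)[C@H](OC(=O)C(C)(C)O[Si](CC)(CC)CC)[C@@H](OC(=O)C(C)C)[C@@H]12 | intermediate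
32 | CNP0220567.2, (6R,7S,8S,9S)-14-hydroxy-9α-(2-hydroxy-2-methylpropanoyloxy)-8β-(2-methylpropanoyloxy)germacra-1(10)Z,4Z,11(13)-trien-12,6α-olide | C=C1C(=O)O[C@@H]2/C=C(/C)CC/C=C(/CO)[C@H](OC(=O)C(C)(C)O)[C@@H](OC(=O)C(C)C)[C@@H]12 | target

Total step count: 17. Longest linear sequence: 13 steps (steps 1–5, 9, 11–17).

Steps most likely to fail

1. Step 14 (key annulation). The ring may present the wrong face of the E-olefin to the alkenylpalladium. The allylpalladium may also lose a β-hydrogen to give a dienyl acrylic acid instead of closing the C–O bond, or zerovalent palladium may ionize the allylic C9 ester. The fallback sets out from 26 and comes back to the route at 29. It replaces the organopalladium pathway by a radical-polar annulation followed by methylenation: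
   - Iodine-atom-transfer radical addition of iodoacetic acid (Et3B/air, EtOH/H2O, 23 °C) should place the carboxymethyl radical on C7 of the diene. The allylic iodide formed by atom transfer lactonizes at C6 to the α-unsubstituted trans-lactone F1.
   - The lactone is the only enolizable carbonyl, so LiN(SiMe3)2 (THF, −78 °C) and then Eschenmoser salt should give the α-(dimethylaminomethyl) lactone F2.
   - Quaternization with MeI and elimination with NaHCO3 then give 29.

2. Step 13 (macrocyclic Suzuki coupling). Oligomerization may outrun closure of the strained ten-membered E,Z-diene, or phosphine-ligated zerovalent palladium may ionize the allylic ester. The fallback sets out from 23 and comes back at 26, bypassing 25. An intramolecular Heck reaction (Pd(OAc)2, P(o-tol)3, Ag2CO3, MeCN, 60 °C, 1 mM) inserts the alkenylpalladium formed at the bromoalkene into the terminal vinyl group in the endo sense. Syn β-hydride elimination then gives the same (4Z,6E)-diene. This fallback makes no compound outside the list (F0).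

3. Step 9 (fragment union). Bromine–lithium exchange may compete, the sensitive aldehyde may enolize, or chelation control may erode and scramble C9. The fallback sets out from 12 and 16 and comes back at 19:
   - Nozaki–Hiyama–Kishi coupling (CrCl2, NiCl2 cat., DMSO/THF, 23 °C) activates only the iodoalkene and gives the allylic alcohol F3 as a C9 epimer mixture.
   - Dess–Martin oxidation gives the enone F4.
   - Corey–Bakshi–Shibata reduction with (S)-2-methyl-CBS-oxazaborolidine and BH3·SMe2 (alkenyl as the large group) should set C9 (S) under reagent control.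

Further compounds
F1 | step 14 | α-unsubstituted trans-lactone (29 without the exocyclic methylene) | C1C(=O)O[C@@H]2/C=C(/C)CC/C=C(/CO[Si](C)(C)C(C)(C)C)[C@H](OC(=O)C(C)(C)O[Si](CC)(CC)CC)[C@@H](OCc3ccc(OC)cc3)[C@@H]12
F2 | step 14 | α-(dimethylaminomethyl) lactone (C11 epimers) | CN(C)CC1C(=O)O[C@@H]2/C=C(/C)CC/C=C(/CO[Si](C)(C)C(C)(C)C)[C@H](OC(=O)C(C)(C)O[Si](CC)(CC)CC)[C@@H](OCc3ccc(OC)cc3)[C@@H]12
F0 | step 13 | none | none
F3 | step 9 | (3S,5Z,9Z)-10-bromo-5-{[(tert-butyldimethylsilyl)oxy]methyl}-3-[(4-methoxybenzyl)oxy]-9-methyldeca-1,5,9-trien-4-ol (C4 epimers) | C=C[C@H](OCc1ccc(OC)cc1)C(O)/C(CO[Si](C)(C)C(C)(C)C)=C\CC/C(C)=C\Br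
F4 | step 9 | (3S,5Z,9Z)-10-bromo-5-{[(tert-butyldimethylsilyl)oxy]methyl}-3-[(4-methoxybenzyl)oxy]-9-methyldeca-1,5,9-trien-4-one | C=C[C@H](OCc1ccc(OC)cc1)C(=O)/C(CO[Si](C)(C)C(C)(C)C)=C\CC/C(C)=C\Br
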